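**Retrosynthetic overview**
- 15 ⇒ 14 (silyl ether removed) ⇒ alcohol 12 + p-coumaric acid 13 (ester C–O bond, Mitsunobu) ⇒ acylsultam 11 (reductive loss of the auxiliary).
- Key disconnection: ring C (the dihydrofuran) of 11 is cut at O1–C2 (phenol + p-quinone methide) and at C3–C3a (two phenoxyl radicals). This leads back to N-feruloylsultam 6 and the 4-alkylguaiacol 8, which a heme peroxidase with H2O2 joins in one operation that also sets C2 and C3.
- Enabling feature: the free 4-OH of ring A (the guaiacyl ring on C2) stands para to C2, so ring A can become a p-quinone methide with C2 as its electrophilic end. O1 on C7a and the neighbouring C3a are the phenol oxygen and the free ortho carbon of a second guaiacyl ring (ring B).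
- Ring order: benzene rings A, B and D (p-coumarate) are bought, and ring C is the only ring made (step 4). The sultam rings are a temporary chiral controller on C9, held one oxidation level above the target.
- 6 ⇐ sultam 1 + acryloyl chloride 2 + 4-bromoguaiacol 5 (N-acylation, Heck reaction); 8 ⇐ dihydroconiferyl alcohol 7.

Key step: step 4

Assumption: the (2R)-sultam is taken to direct bond formation to the Re face of C8 (the later C3), as it does in other additions at the α-carbon of its N-enoyl derivatives. Should the coupling show the opposite sense, the equally available (2S)-sultam is used and nothing else changes.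

**Step 1**
Reactants: 1 (2R)-bornane-10,2-sultam; 2 acryloyl chloride
Product: 4 N-acryloyl-(2R)-bornane-10,2-sultam, via sodium sultamide 3 (not isolated)
Conditions: NaH (1.1 equiv), toluene, rt; then 2 (1.2 equiv), 0 °C to rt
Reagents that add atoms: none
Why: N-acylation of the sulfonamide anion by an acid chloride is the standard way of loading this auxiliary and touches no stereocentre.

**Step 2**
Reactants: 4 N-acryloyl-(2R)-bornane-10,2-sultam; 5 4-bromo-2-methoxyphenol
Product: 6 N-[(E)-feruloyl]-(2R)-bornane-10,2-sultam
Conditions: Pd(OAc)2 (3 mol %), P(o-tol)3 (9 mol %), Et3N (2 equiv), MeCN, 85 °C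
Reagents that add atoms: none
Why: In this Heck reaction, zerovalent palladium formed in situ inserts into the C–Br bond, and syn carbopalladation at the terminal acrylimide carbon followed by syn β-hydride elimination should give only the E-alkene, free phenols being tolerated.

**Step 3**
Reactants: 7 dihydroconiferyl alcohol
Product: 8 4-[3-(tert-butyldimethylsilyloxy)propyl]-2-methoxyphenol
Conditions: TBSCl (1.05 equiv), imidazole (2 equiv), CH2Cl2, 0 °C
Reagents that add atoms: tert-butyldimethylsilyl chloride (TBSCl), CC(C)(C)[Si](C)(C)Cl
Why: In this chemoselective silyl ether protection, the unhindered primary alcohol should react under imidazole catalysis ahead of the ortho-methoxy, hydrogen-bonded phenol, which stays free for step 4.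

**Step 4**
Reactants: 6 N-[(E)-feruloyl]-(2R)-bornane-10,2-sultam; 8 4-[3-(tert-butyldimethylsilyloxy)propyl]-2-methoxyphenol
Product: 11 N-{[(2R,3R)-5-[3-(tert-butyldimethylsilyloxy)propyl]-2-(4-hydroxy-3-methoxyphenyl)-7-methoxy-2,3-dihydro-1-benzofuran-3-yl]carbonyl}-(2R)-bornane-10,2-sultam (trans), via dienone quinone methide 9 (not isolated), via phenol quinone methide 10 (not isolated)
Conditions: horseradish peroxidase (heme peroxidase, EC 1.11.1.7, cat.), 8 (4 equiv), acetone/citrate–phosphate buffer pH 4.5 (1:1), rt; 6 (in acetone) and aq. H2O2 (1.5 equiv) fed together by syringe pump over 8 h; excess 8 recovered; chromatography, then crystallisation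
Reagents that add atoms: none
Why: The peroxidase, turned over by H2O2, removes one electron and one proton from each phenol; the radical of 6 (spin on C8, alpha to the imide carbonyl) and the radical of 8 (spin on the free ring carbon ortho to its oxygen) combine to 9, ring B re-aromatises by enolisation to 10, and the freed phenol oxygen adds to the benzylic end of the ring A p-quinone methide, which forms O1–C2 and re-aromatises ring A. The closest known reaction type is the biomimetic 8–5′ oxidative phenol coupling, run with peroxidase/H2O2 or Ag2O on ferulates and on N-feruloyl derivatives of chiral auxiliaries, together with the slow-feed peroxidase cross-coupling of hydroxycinnamyl monomers onto 4-alkylguaiacol units. Ring C, the only ring closed, forms by a 5-exo-trig 1,6-conjugate (oxa-Michael) addition. C3 is set in the radical combination by the sultam, whose s-cis enoyl rotamer with the carbonyl anti to the sulfonyl group should leave the Re face of C8 open, and C2 is set relative to C3 in the ring closure, which places aryl and acyl groups trans and, being reversible through the quinone methide, should drain to that more stable isomer; the minor (2S,3S) product is a diastereomer of 11 and is removed on purification. The step needs cross- over homo-coupling and C- over O-attack on 8: the excess of cheap 8, the slow joint feed of 6 and H2O2 and the polarity match between the electron-poor C8 radical and the electron-rich alkylguaiacoxyl radical serve the first, while the known bias of acyl-substituted C8 radicals for the 8–5′ mode, the 4-alkyl group blocking the para carbon of 8 and the acetone-rich acidic medium serve the second. A small oxidant strong enough for both phenols would also attack the product phenol and the alkene, whereas the enzyme doses single electrons at the rate of the H2O2 feed, 8 can relay oxidation to the bulky 6, and the excess of 8 shields 11.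

**Step 5**
Reactants: 11 coupled acylsultam
Product: 12 [(2R,3S)-5-[3-(tert-butyldimethylsilyloxy)propyl]-2-(4-hydroxy-3-methoxyphenyl)-7-methoxy-2,3-dihydro-1-benzofuran-3-yl]methanol
Conditions: LiBH4 (3 equiv), THF, 0 °C to rt; aq. NH4Cl
Reagents that add atoms: none
Why: In this reductive cleavage of an N-acylsultam, hydride attacks the sulfonyl-activated exocyclic carbonyl faster than C3 is deprotonated, so both stereocentres should be kept (the C3 descriptor changes only by priority), the silyl and aryl ethers are inert, and 1 is recovered.

**Step 6**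
Reactants: 12 primary alcohol; 13 (E)-p-coumaric acid
Product: 14 [(2R,3S)-5-[3-(tert-butyldimethylsilyloxy)propyl]-2-(4-hydroxy-3-methoxyphenyl)-7-methoxy-2,3-dihydro-1-benzofuran-3-yl]methyl (E)-3-(4-hydroxyphenyl)prop-2-enoate
Conditions: 13 (1.2 equiv), PPh3 (1.3 equiv), DIAD (1.3 equiv), THF, 0 °C to rt
Reagents that add atoms: none
Why: In this Mitsunobu esterification only the aliphatic alcohol is activated and only the carboxylic acid is acidic enough to act as the nucleophile, so the free phenols of both partners should stay untouched, and the reacting carbon is not stereogenic.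

**Step 7**
Reactants: 14 silyl-protected ester
Product: 15 target, (2R,3S)-dihydrodehydrodiconiferyl alcohol 9-O-(E)-p-coumarate
Conditions: Et3N·3HF (5 equiv), THF, rt
Reagents that add atoms: none
Why: Fluoride-mediated desilylation under nearly neutral conditions frees the primary alcohol without ester migration, ester cleavage or opening of the phenolic benzyl aryl ether, so C2 and C3 are not disturbed.

**Compound list**
1 | (2R)-bornane-10,2-sultam, (1S,2R,4R)-(−)-2,10-camphorsultam | CC1(C)[C@@H]2CC[C@]13CS(=O)(=O)N[C@@H]3C2 | starting material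
2 | acryloyl chloride | C=CC(=O)Cl | starting material
3 | sodium salt of 1 (sodium sultamide) | CC1(C)[C@@H]2CC[C@]13CS(=O)(=O)[N-][C@@H]3C2.[Na+] | intermediate
4 | N-acryloyl-(2R)-bornane-10,2-sultam | C=CC(=O)N1[C@@H]2C[C@H]3CC[C@]2(CS1(=O)=O)C3(C)C | intermediate
5 | 4-bromo-2-methoxyphenol | COc1cc(Br)ccc1O | starting material
6 | N-[(E)-3-(4-hydroxy-3-methoxyphenyl)prop-2-enoyl]-(2R)-bornane-10,2-sultam | COc1cc(/C=C/C(=O)N2[C@@H]3C[C@H]4CC[C@]3(CS2(=O)=O)C4(C)C)ccc1O | intermediate
7 | dihydroconiferyl alcohol, 4-(3-hydroxypropyl)-2-methoxyphenol | COc1cc(CCCO)ccc1O | starting material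
8 | 4-[3-(tert-butyldimethylsilyloxy)propyl]-2-methoxyphenol | COc1cc(CCCO[Si](C)(C)C(C)(C)C)ccc1O | intermediate
9 | first C8–C5′ adduct: ring A p-quinone methide, ring B cyclohexa-2,4-dienone (C8 as in 11; the ring sp3 carbon and the exocyclic alkene geometry are transient and left open) | O=C1C=CC(=C[C@H](C(=O)N2[C@@H]3C[C@H]4CC[C@]3(CS2(=O)=O)C4(C)C)C2C=C(CCCO[Si](C)(C)C(C)(C)C)C=C(OC)C2=O)C=C1OC | intermediate
10 | (8S)-phenol p-quinone methide after enolisation of ring B (exocyclic alkene geometry left open) | O=C1C=CC(=C[C@H](C(=O)N2[C@@H]3C[C@H]4CC[C@]3(CS2(=O)=O)C4(C)C)c2cc(CCCO[Si](C)(C)C(C)(C)C)cc(OC)c2O)C=C1OC | intermediate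
11 | trans-(2R,3R)-2-aryl-2,3-dihydrobenzofuran-3-carbonyl sultam | COc1cc([C@@H]2Oc3c(OC)cc(CCCO[Si](C)(C)C(C)(C)C)cc3[C@H]2C(=O)N2[C@@H]3C[C@H]4CC[C@]3(CS2(=O)=O)C4(C)C)ccc1O | intermediate
12 | (2R,3S)-3-hydroxymethyl compound, side chain as TBS ether | COc1cc([C@@H]2Oc3c(OC)cc(CCCO[Si](C)(C)C(C)(C)C)cc3[C@H]2CO)ccc1O | intermediate
13 | (E)-p-coumaric acid | OC(=O)/C=C/c1ccc(O)cc1 | starting material
14 | (2R,3S)-p-coumarate ester, side chain as TBS ether | COc1cc([C@@H]2Oc3c(OC)cc(CCCO[Si](C)(C)C(C)(C)C)cc3[C@H]2COC(=O)/C=C/c2ccc(O)cc2)ccc1O | intermediate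
15 | CNP0202924.1 | COc1cc([C@@H]2Oc3c(OC)cc(CCCO)cc3[C@H]2COC(=O)/C=C/c2ccc(O)cc2)ccc1O | target

**Totals**
Total step count: 7. Longest linear sequence: 6 (steps 1, 2, 4, 5, 6, 7).

**Steps most likely to fail**

**Step 4.**
- What may go wrong:
  - homo-coupling of either phenol outruns the cross-coupling;
  - C8 couples to the oxygen of 8 instead of its ortho carbon;
  - the product phenol is over-oxidised;
  - facial selectivity at C8 is poor.
- Fallback, setting out from 6 and coming back at 12:
  - The cross-coupling is given up and 6 is coupled with itself (Ag2O, CH2Cl2, rt), the reaction of closest precedent, to the 8–5′ dehydrodimer bis-sultam F1.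
  - H2 over Pd/C in EtOAc saturates the remaining enoyl double bond to the saturated bis-sultam F2.
  - LiBH4 in THF removes both auxiliaries to (7R,8S)-dihydrodehydrodiconiferyl alcohol F3.
  - One equivalent of TBSCl with imidazole at −20 °C should silylate the unhindered side-chain alcohol ahead of the β-branched C3 hydroxymethyl group and the phenol, which gives 12.

**Step 6.**
- What may go wrong: a phenol oxygen is alkylated in place of the carboxylate, or the activated β-branched alcohol eliminates toward the exocyclic alkene.
- Fallback, setting out from 12 and coming back at 14: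
  - The alcohol is made the nucleophile instead of the electrophile.
  - An excess of 4-acetoxycinnamoyl chloride F4 (from commercial 4-acetoxycinnamic acid and SOCl2) with pyridine and DMAP acylates both the C3 hydroxymethyl group and the ring A phenol to the bis(4-acetoxycinnamate) F5.
  - Pyrrolidine in CH2Cl2 then cleaves by aminolysis only the three aryl esters and leaves the alkyl ester, which gives 14.

**Step 5.**
- What may go wrong: C3 is deprotonated ahead of hydride delivery, followed by epimerisation or β-elimination of the ring oxygen with opening of ring C, or the auxiliary is released incompletely from the hindered carbonyl.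
- Fallback, setting out from 11 and coming back at 12:
  - The auxiliary is first exchanged under Lewis-acidic, non-basic conditions (Ti(OEt)4, EtOH, reflux) to the ethyl (2R,3R)-dihydrobenzofuran-3-carboxylate F6.
  - This ester is reduced with i-Bu2AlH in toluene at −78 °C to 0 °C to 12.

**Further compounds**
F1 | step 4 | 8–5′ dehydrodimer of 6, (2R,3R), bis-sultam with E-enoyl side chain | COc1cc([C@@H]2Oc3c(OC)cc(/C=C/C(=O)N4[C@@H]5C[C@H]6CC[C@]5(CS4(=O)=O)C6(C)C)cc3[C@H]2C(=O)N2[C@@H]3C[C@H]4CC[C@]3(CS2(=O)=O)C4(C)C)ccc1O
F2 | step 4 | saturated bis-sultam, (2R,3R) | COc1cc([C@@H]2Oc3c(OC)cc(CCC(=O)N4[C@@H]5C[C@H]6CC[C@]5(CS4(=O)=O)C6(C)C)cc3[C@H]2C(=O)N2[C@@H]3C[C@H]4CC[C@]3(CS2(=O)=O)C4(C)C)ccc1O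
F3 | step 4 | (7R,8S)-dihydrodehydrodiconiferyl alcohol | COc1cc([C@@H]2Oc3c(OC)cc(CCCO)cc3[C@H]2CO)ccc1O
F4 | step 6 | (E)-4-acetoxycinnamoyl chloride | CC(=O)Oc1ccc(/C=C/C(=O)Cl)cc1
F5 | step 6 | bis(4-acetoxycinnamate) of 12 (alkyl ester at C3–CH2O, aryl ester on ring A) | COc1cc([C@@H]2Oc3c(OC)cc(CCCO[Si](C)(C)C(C)(C)C)cc3[C@H]2COC(=O)/C=C/c2ccc(OC(C)=O)cc2)ccc1OC(=O)/C=C/c1ccc(OC(C)=O)cc1
F6 | step 5 | ethyl (2R,3R)-5-[3-(tert-butyldimethylsilyloxy)propyl]-2-(4-hydroxy-3-methoxyphenyl)-7-methoxy-2,3-dihydro-1-benzofuran-3-carboxylate | COc1cc([C@@H]2Oc3c(OC)cc(CCCO[Si](C)(C)C(C)(C)C)cc3[C@H]2C(=O)OCC)ccc1O
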